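**Plan**
Feature: on the lactone ring (O1, C2 carbonyl, C3 carbinol, C4, C5) the ArCH2 groups of C3 and C4 stand on the same face, so their benzylic carbons can be joined through one sulfur atom into a thiolane ring cis-fused along C3–C4.
Cuts: the two benzylic C–H bonds go back to C–S bonds. Then C3–CH(Ar) and C4–CH(Ar) are cut together, leaving a symmetrical 1,3-diaryl thiocarbonyl ylide and a 3-acetoxy-5-menthyloxybutenolide.
Forward: the lactone ring is made first from furfural (photooxygenation, menthyl acetal, dihydroxylation, acetylation–elimination). The ylide precursor comes from vanillin through the dibenzyl sulfide, C-silylation and α-chlorination.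
The [3+2] cycloaddition then closes the thiolane. Ni2B removes sulfur, KOH/NaBH4 turns the acetal carbon C5 into CH2 and frees the C3 hydroxyl, and hydrogenolysis frees the phenols.
Stereochemistry: (−)-menthol fixes C5 as R by crystallisation. The C5 menthyloxy group sends the dipole to the opposite face (C4), suprafacial addition sets C3 and makes the benzyl groups cis, and C5 is erased at the end.

Key step: step 11

Assumption: 15 and 16 are carried as stereoisomer mixtures because their sulfur-bound centres disappear in the planar ylide; Ar = 4-benzyloxy-3-methoxyphenyl, menthyl = (1R,2S,5R)-2-isopropyl-5-methylcyclohexyl, and monocyclic lactones are numbered O1, C2 (carbonyl), C3, C4, C5.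

Step 1
Reactants: 1 furfural
Product: 3 5-hydroxyfuran-2(5H)-one (racemic), via furfural endoperoxide 2 (not isolated)
Conditions: O2, methylene blue (cat.), MeOH, hν (visible), rt
Reagents that add atoms: dioxygen, O=O
Why: Singlet oxygen adds across the furan in a [4+2] cycloaddition and methanol then removes the formyl group of 2 as its formate ester (dye-sensitised photooxygenation of furfural), which should leave the racemic γ-hydroxybutenolide.

Step 2
Reactants: 3 5-hydroxyfuran-2(5H)-one; 4 (−)-menthol
Product: 5 (5R)-5-[(1R,2S,5R)-menthyloxy]furan-2(5H)-one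
Conditions: p-TsOH (cat.), toluene, reflux, azeotropic removal of water; crystallisation from hexane, mother liquor re-equilibrated with the acid and crystallised again
Reagents that add atoms: none
Why: Acid-catalysed acetalisation of the pseudo-acid gives both C5 epimers, which interconvert under the acid while the (5R) epimer crystallises (crystallisation-induced diastereomer transformation), so C5 is set by the menthol stereocentres.

Step 3
Reactants: 5 (5R)-5-[(1R,2S,5R)-menthyloxy]furan-2(5H)-one
Product: 6 (3S,4R,5R)-3,4-dihydroxy-5-[(1R,2S,5R)-menthyloxy]dihydrofuran-2(3H)-one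
Conditions: OsO4 (cat.), N-methylmorpholine N-oxide, acetone–H2O, rt
Reagents that add atoms: N-methylmorpholine N-oxide, C[N+]1([O-])CCOCC1; water, O (both oxygens are handed on through OsO4, O=[Os](=O)(=O)=O)
Why: OsO4-catalysed syn-dihydroxylation of the butenolide C3=C4 bond should take place on the face away from the menthyloxy group, and the two new centres are only temporary because step 4 makes C3 and C4 planar again.

Step 4
Reactants: 6 (3S,4R,5R)-3,4-dihydroxy-5-[(1R,2S,5R)-menthyloxy]dihydrofuran-2(3H)-one
Product: 8 (5R)-3-acetoxy-5-[(1R,2S,5R)-menthyloxy]furan-2(5H)-one, via diacetate 7 (not isolated)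
Conditions: Ac2O, Et3N (excess), DMAP (cat.), CH2Cl2, 0 °C to rt
Reagents that add atoms: acetic anhydride, CC(=O)OC(C)=O
Why: Acetylation of both hydroxyls is followed by E1cB loss of the C4 acetate (H-3 is α to the lactone carbonyl and anti to the leaving group), the β-elimination by which acylated aldonolactones give 2-acyloxybutenolides, and the mild amine base should leave C5 untouched.

Step 5
Reactants: 9 vanillin
Product: 10 4-benzyloxy-3-methoxybenzaldehyde
Conditions: BnBr, K2CO3, DMF, rt
Reagents that add atoms: benzyl bromide, BrCc1ccccc1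
Why: Williamson ether synthesis on the phenoxide gives a protecting group that tolerates organolithium, fluoride, Ni2B and hydroxide and leaves by hydrogenolysis at the end.

Step 6
Reactants: 10 4-benzyloxy-3-methoxybenzaldehyde
Product: 11 (4-benzyloxy-3-methoxyphenyl)methanol
Conditions: NaBH4, MeOH, 0 °C
Reagents that add atoms: none
Why: Borohydride reduction of an aromatic aldehyde is fast and touches neither ether.

Step 7
Reactants: 11 (4-benzyloxy-3-methoxyphenyl)methanol
Product: 12 4-benzyloxy-3-methoxybenzyl chloride
Conditions: SOCl2, CH2Cl2, 0 °C; used crude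
Reagents that add atoms: thionyl chloride, O=S(Cl)Cl
Why: Deoxychlorination of an electron-rich benzylic alcohol with thionyl chloride runs readily at low temperature, and the labile chloride is taken on without purification.

Step 8
Reactants: 12 4-benzyloxy-3-methoxybenzyl chloride (two molecules)
Product: 13 bis(4-benzyloxy-3-methoxybenzyl) sulfide
Conditions: Na2S·9H2O, DMF, 0 °C to rt
Reagents that add atoms: sodium sulfide, [Na+].[Na+].[S-2]
Why: Two successive SN2 displacements by sulfide and then thiolate on a reactive benzylic chloride give the symmetrical sulfide, and the dipolar aprotic solvent keeps solvolysis down.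

Step 9
Reactants: 13 bis(4-benzyloxy-3-methoxybenzyl) sulfide
Product: 15 4-benzyloxy-3-methoxybenzyl (4-benzyloxy-3-methoxyphenyl)(trimethylsilyl)methyl sulfide (racemic), via lithiated sulfide 14 (not isolated)
Conditions: n-BuLi (1.05 equiv), THF, −78 °C; Me3SiCl, −78 °C to rt
Reagents that add atoms: chlorotrimethylsilane, C[Si](C)(C)Cl
Why: The benzylic C–H next to sulfur is the most acidic site, so α-lithiation gives 14, which is kept cold to hold back thio-Wittig rearrangement and is trapped on carbon by the chlorosilane, the new centre being racemic and of no consequence.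

Step 10
Reactants: 15 4-benzyloxy-3-methoxybenzyl (4-benzyloxy-3-methoxyphenyl)(trimethylsilyl)methyl sulfide
Product: 16 chloro(4-benzyloxy-3-methoxyphenyl)methyl (4-benzyloxy-3-methoxyphenyl)(trimethylsilyl)methyl sulfide (diastereomer mixture)
Conditions: N-chlorosuccinimide (1.0 equiv), benzene, 0 °C to rt, dark; filtered, concentrated, used at once
Reagents that add atoms: N-chlorosuccinimide, O=C1CCC(=O)N1Cl
Why: Pummerer-type α-chlorination of a sulfide with NCS should pick the open ArCH2 site with its two accessible hydrogens over the C–H flanked by SiMe3 and aryl, and the C–Si bond of α-silyl sulfides is known to survive this reagent.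

Step 11
Reactants: 8 (5R)-3-acetoxy-5-[(1R,2S,5R)-menthyloxy]furan-2(5H)-one; 16 chloro(4-benzyloxy-3-methoxyphenyl)methyl (4-benzyloxy-3-methoxyphenyl)(trimethylsilyl)methyl sulfide
Product: 18 (1R,3aR,6aR)-3a-acetoxy-4,6-bis(4-benzyloxy-3-methoxyphenyl)-1-[(1R,2S,5R)-menthyloxy]tetrahydro-1H,3H-thieno[3,4-c]furan-3-one (mixture at C4/C6), via thiocarbonyl ylide 17 (not isolated)
Conditions: CsF (dried), MeCN, rt; 16 (2–3 equiv) added slowly to 8 and CsF
Reagents that add atoms: none
Why: Fluoride takes the silyl group of 16 while chloride departs from the other α-carbon (1,3-elimination), which releases the planar 4π-electron dipole 17, and its high-lying HOMO combines with the LUMO of the lactone-conjugated C3=C4 bond of 8 in a concerted suprafacial [3+2] cycloaddition. The closest known reaction type is the addition of fluoride-generated thiocarbonyl ylides to 5-alkoxybutenolides and other cyclic enoates, so the aryl groups on the dipole and the weakly donating acetoxy group on the alkene are new substituents on a known pairing. The thiolane ring closes in the intermolecular cycloaddition itself, C3–CH(Ar) and C4–CH(Ar) being formed together on one face, so the ring fusion can only be cis. C4 of the lactone (C6a of 18) is controlled by the neighbouring C5 menthyloxy group, which blocks its own face, and C3 (C3a) follows from the suprafacial mode, so acetoxy and H-4 end up on the menthyloxy face, whereas the two sulfur-bearing carbons depend on ylide geometry and endo or exo approach, are expected as a mixture and need no control because step 12 turns them into CH2. The step needs π-facial selectivity, secured by the acetal substituent next to the reacting carbon, and trapping of 17 ahead of its electrocyclisation to a thiirane, served by slow addition of excess 16 to a concentrated solution of 8, while regioselectivity does not arise because the dipole is symmetrical. Any adduct derived from C5-epimerised 8 would be a diastereomer thanks to the menthyl group and can be removed by chromatography or crystallisation.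

Step 12
Reactants: 18 cycloadduct
Product: 19 (3R,4R,5R)-3-acetoxy-3,4-bis(4-benzyloxy-3-methoxybenzyl)-5-[(1R,2S,5R)-menthyloxy]dihydrofuran-2(3H)-one
Conditions: NiCl2·6H2O, NaBH4, THF–MeOH, 0 °C
Reagents that add atoms: none
Why: Ni2B formed in the flask hydrogenolyses both benzylic C–S bonds (reductive desulfurisation), which converges the isomer mixture to one compound with two cis ArCH2 groups, does not involve C3, C4 or C5, and should spare the benzyl ethers, while partial loss of acetate would be harmless since step 13 removes it.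

Step 13
Reactants: 19 (3R,4R,5R)-3-acetoxy-3,4-bis(4-benzyloxy-3-methoxybenzyl)-5-[(1R,2S,5R)-menthyloxy]dihydrofuran-2(3H)-one
Product: 22 (3R,4S)-3,4-bis(4-benzyloxy-3-methoxybenzyl)-3-hydroxydihydrofuran-2(3H)-one, via aldehyde acid 20 (not isolated), via dihydroxy acid 21 (not isolated)
Conditions: NaBH4 (excess), KOH, EtOH–THF–H2O, 0 °C to rt; then 2 M HCl, rt
Reagents that add atoms: potassium hydroxide, [K+].[OH-] (its oxygen enters the carboxyl group of 20 and 21 and can remain as the lactone carbonyl oxygen of 22)
Why: Hydroxide cleaves the acetate and opens the lactone acetal, the hemiacetal so exposed drops menthol, the aldehyde of 20 is reduced by the borohydride already present before it can enolise so that C4 is kept, and acid closes 21 to the γ-lactone with C2 still the carbonyl and C5 now CH2 (saponification, borohydride reduction and lactonisation as practised on 3,4-dibenzyl-5-menthyloxybutyrolactones).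

Step 14
Reactants: 22 (3R,4S)-3,4-bis(4-benzyloxy-3-methoxybenzyl)-3-hydroxydihydrofuran-2(3H)-one
Product: 23 epinortrachelogenin, (3R,4S)-3-hydroxy-3,4-bis(4-hydroxy-3-methoxybenzyl)dihydrofuran-2(3H)-one
Conditions: H2 (1 atm), 10% Pd/C, EtOAc–EtOH, rt
Reagents that add atoms: none
Why: Catalytic hydrogenolysis removes both aryl benzyl ethers under neutral conditions that affect neither the lactone, the non-benzylic tertiary alcohol nor the two stereocentres.

**Compound list**
1 | furfural | O=Cc1ccco1 | starting material
2 | furfural endoperoxide, 2,3,7-trioxabicyclo[2.2.1]hept-5-ene-1-carbaldehyde (racemic) | O=CC12C=CC(OO1)O2 | intermediate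
3 | 5-hydroxyfuran-2(5H)-one (racemic) | O=C1C=CC(O)O1 | intermediate
4 | (−)-menthol | C[C@@H]1CC[C@H]([C@@H](C1)O)C(C)C | starting material
5 | (5R)-5-[(1R,2S,5R)-menthyloxy]furan-2(5H)-one | O=C1O[C@@H](O[C@@H]2C[C@H](C)CC[C@H]2C(C)C)C=C1 | intermediate
6 | (3S,4R,5R)-3,4-dihydroxy-5-[(1R,2S,5R)-menthyloxy]dihydrofuran-2(3H)-one | O=C1O[C@@H](O[C@@H]2C[C@H](C)CC[C@H]2C(C)C)[C@H](O)[C@@H]1O | intermediate
7 | (3S,4R,5R)-3,4-diacetoxy-5-[(1R,2S,5R)-menthyloxy]dihydrofuran-2(3H)-one | O=C1O[C@@H](O[C@@H]2C[C@H](C)CC[C@H]2C(C)C)[C@H](OC(C)=O)[C@@H]1OC(C)=O | intermediate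
8 | (5R)-3-acetoxy-5-[(1R,2S,5R)-menthyloxy]furan-2(5H)-one | O=C1O[C@@H](O[C@@H]2C[C@H](C)CC[C@H]2C(C)C)C=C1OC(C)=O | intermediate
9 | vanillin | COc1cc(C=O)ccc1O | starting material
10 | 4-benzyloxy-3-methoxybenzaldehyde | COc1cc(C=O)ccc1OCc1ccccc1 | intermediate
11 | (4-benzyloxy-3-methoxyphenyl)methanol | COc1cc(CO)ccc1OCc1ccccc1 | intermediate
12 | 4-benzyloxy-3-methoxybenzyl chloride | COc1cc(CCl)ccc1OCc1ccccc1 | intermediate
13 | bis(4-benzyloxy-3-methoxybenzyl) sulfide | COc1cc(CSCc2ccc(OCc3ccccc3)c(OC)c2)ccc1OCc1ccccc1 | intermediate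
14 | α-lithio derivative of 13 | COc1cc(CSC([Li])c2ccc(OCc3ccccc3)c(OC)c2)ccc1OCc1ccccc1 | intermediate
15 | 4-benzyloxy-3-methoxybenzyl (4-benzyloxy-3-methoxyphenyl)(trimethylsilyl)methyl sulfide (racemic) | COc1cc(CSC([Si](C)(C)C)c2ccc(OCc3ccccc3)c(OC)c2)ccc1OCc1ccccc1 | intermediate
16 | chloro(4-benzyloxy-3-methoxyphenyl)methyl (4-benzyloxy-3-methoxyphenyl)(trimethylsilyl)methyl sulfide (diastereomer mixture) | COc1cc(C(Cl)SC([Si](C)(C)C)c2ccc(OCc3ccccc3)c(OC)c2)ccc1OCc1ccccc1 | intermediate
17 | 1,3-bis(4-benzyloxy-3-methoxyphenyl) thiocarbonyl ylide | COc1cc([CH-][S+]=Cc2ccc(OCc3ccccc3)c(OC)c2)ccc1OCc1ccccc1 | intermediate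
18 | (1R,3aR,6aR)-3a-acetoxy-4,6-bis(4-benzyloxy-3-methoxyphenyl)-1-[(1R,2S,5R)-menthyloxy]tetrahydro-1H,3H-thieno[3,4-c]furan-3-one, thiolane anti to menthyloxy, mixture at C4/C6 | O=C1O[C@@H](O[C@@H]2C[C@H](C)CC[C@H]2C(C)C)[C@@H]2C(c3ccc(OCc4ccccc4)c(OC)c3)SC(c3ccc(OCc4ccccc4)c(OC)c3)[C@]12OC(C)=O | intermediate
19 | (3R,4R,5R)-3-acetoxy-3,4-bis(4-benzyloxy-3-methoxybenzyl)-5-[(1R,2S,5R)-menthyloxy]dihydrofuran-2(3H)-one | O=C1O[C@@H](O[C@@H]2C[C@H](C)CC[C@H]2C(C)C)[C@H](Cc2ccc(OCc3ccccc3)c(OC)c2)[C@@]1(Cc2ccc(OCc3ccccc3)c(OC)c2)OC(C)=O | intermediate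
20 | (2R,3R)-2,3-bis(4-benzyloxy-3-methoxybenzyl)-2-hydroxy-4-oxobutanoic acid (potassium salt in the flask) | O=C[C@H](Cc1ccc(OCc2ccccc2)c(OC)c1)[C@](O)(Cc1ccc(OCc2ccccc2)c(OC)c1)C(=O)O | intermediate
21 | (2R,3S)-2,3-bis(4-benzyloxy-3-methoxybenzyl)-2,4-dihydroxybutanoic acid (potassium salt in the flask) | OC[C@H](Cc1ccc(OCc2ccccc2)c(OC)c1)[C@](O)(Cc1ccc(OCc2ccccc2)c(OC)c1)C(=O)O | intermediate
22 | (3R,4S)-3,4-bis(4-benzyloxy-3-methoxybenzyl)-3-hydroxydihydrofuran-2(3H)-one | COc1cc(C[C@H]2COC(=O)[C@@]2(O)Cc2ccc(OCc3ccccc3)c(OC)c2)ccc1OCc1ccccc1 | intermediate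
23 | epinortrachelogenin | COc1cc(C[C@H]2COC(=O)[C@@]2(O)Cc2ccc(O)c(OC)c2)ccc1O | target

**Totals and risks**
Total step count: 14. Longest linear sequence: 10 steps (steps 5 to 14, from vanillin).

1. Step 11.
   - What may go wrong: addition to a trisubstituted, acetoxy-bearing double bond may be slower than ring closure of the dipole and loss of sulfur. Basic fluoride may also strip the enol acetate or epimerise C5.

2. Step 10.
   - What may go wrong: chlorination may go to the silyl-bearing carbon, the electron-rich benzyl–sulfur bond may fragment after S-chlorination, and the product may hydrolyse on handling.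
   - The fallback sets out from 15 and comes back at 18. It replaces halide and fluoride activation by a sila-Pummerer release of the same dipole.
   - A second kinetic lithiation of 15 at the free ArCH2 site (n-BuLi, THF, −78 °C) and quench with Me3SiCl gives the bis-silyl sulfide F1.
   - 3-Chloroperbenzoic acid in CH2Cl2 at low temperature gives the bis-silyl sulfoxide F2, which is not stored.
   - The solution of F2 is warmed with 8 in DMF. Silicon migrates to oxygen and the second silyl group is removed by the silanolate, which releases 17 under neutral, fluoride-free conditions and leads to 18.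

3. Step 13.
   - What may go wrong: the liberated aldehyde may enolise before it is reduced (epimerisation at C4, retro-aldol cleavage of C3–C4), or hydride may attack the lactone carbonyl before the ring is opened.
   - The fallback sets out from 18 and comes back at 22. It never frees an aldehyde.
   - Acetal exchange of 18 with PhSH and BF3·OEt2 in CH2Cl2 at −20 °C replaces menthyloxy by phenylthio and gives the phenylthio lactone F3 (configuration at C1 irrelevant).
   - Excess Ni2B cleaves all three C–S bonds at once and gives the acetoxy lactone F4, in which C5 is already CH2.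
   - K2CO3 in MeOH removes the acetate and gives 22.

**Further compounds**
F1 | step 10 | bis[(4-benzyloxy-3-methoxyphenyl)(trimethylsilyl)methyl] sulfide (stereoisomer mixture) | COc1cc(C(SC([Si](C)(C)C)c2ccc(OCc3ccccc3)c(OC)c2)[Si](C)(C)C)ccc1OCc1ccccc1
F2 | step 10 | bis[(4-benzyloxy-3-methoxyphenyl)(trimethylsilyl)methyl] sulfoxide (stereoisomer mixture) | COc1cc(C([Si](C)(C)C)S(=O)C([Si](C)(C)C)c2ccc(OCc3ccccc3)c(OC)c2)ccc1OCc1ccccc1
F3 | step 13 | (3aR,6aS)-3a-acetoxy-4,6-bis(4-benzyloxy-3-methoxyphenyl)-1-(phenylthio)tetrahydro-1H,3H-thieno[3,4-c]furan-3-one (mixture at C1, C4, C6) | O=C1OC(Sc2ccccc2)[C@@H]2C(c3ccc(OCc4ccccc4)c(OC)c3)SC(c3ccc(OCc4ccccc4)c(OC)c3)[C@]12OC(C)=O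
F4 | step 13 | (3R,4S)-3-acetoxy-3,4-bis(4-benzyloxy-3-methoxybenzyl)dihydrofuran-2(3H)-one | COc1cc(C[C@H]2COC(=O)[C@@]2(OC(C)=O)Cc2ccc(OCc3ccccc3)c(OC)c2)ccc1OCc1ccccc1
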